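The orsellinoyl ring A is not coupled as an arene; it is grown on the finished depside ester. Its carbons C6, C1, C2 and C3 (bearing methyl, the ester carbonyl, oxygen and H) are carried as C6, C5, C4 and C3 of a 4-benzyloxy-6-methyl-2-pyrone-5-carboxylate already esterified to O4 of the heptylresorcylate ring B. C4, its hydroxyl oxygen and C5 are delivered by a ketene bis(silyl) acetal. One inverse-demand [4+2] addition forms C3–C4 and C5–C6, and loss of CO2 and silanol aromatises ring A with its 4-hydroxyl free. The precursor is the fully benzylated aryl pyrone ester; hydrogenolysis ends the route.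

Key step: step 7

Remark: ring A and ring B locants follow benzoate numbering (C1 carries the carboxyl carbon); pyrone locants follow 2H-pyran-2-one numbering (O1, C2 the lactone carbonyl); the target has no stereocentre.

Step 1
Reactants: 1 5-heptylresorcinol
Product: 2 6-heptyl-2,4-dihydroxybenzoic acid
Conditions: MeOMgOCO2Me (2 M in DMF, 4 equiv), 120 °C, N2 stream; then ice-cold 2 M HCl
Reagents that add atoms: methyl magnesium carbonate (MeOMgOCO2Me), COC(=O)O[Mg]OC
Why: Kolbe–Schmitt-type carboxylation with methyl magnesium carbonate should occur ortho to one hydroxyl and para to the other (the site that 5-alkylresorcinols also offer to formylation), and chelation of the new salicylate to magnesium holds the carboxyl group until the cold acid quench.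

Step 2
Reactants: 2 6-heptyl-2,4-dihydroxybenzoic acid
Product: 3 benzyl 6-heptyl-2,4-dihydroxybenzoate
Conditions: BnBr (1.05 equiv), KHCO3 (1.2 equiv), DMF, rt
Reagents that add atoms: benzyl bromide, BrCc1ccccc1
Why: SN2 O-alkylation of the carboxylate, since hydrogencarbonate ionises only the carboxylic acid and leaves both phenols unalkylated.

Step 3
Reactants: 3 benzyl 6-heptyl-2,4-dihydroxybenzoate; 4 2,2,6-trimethyl-4H-1,3-dioxin-4-one
Product: 6 benzyl 6-heptyl-2-hydroxy-4-[(3-oxobutanoyl)oxy]benzoate, via acetylketene 5 (not isolated)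
Conditions: 4 (1.1 equiv), toluene, 110 °C, acetone distilled off
Reagents that add atoms: none
Why: Retro-[4+2] thermolysis of the dioxinone releases acetylketene, which acetoacetylates the free 4-hydroxyl, while the 2-hydroxyl, hydrogen-bonded to the ester carbonyl, is much less nucleophilic.

Step 4
Reactants: 6 benzyl 6-heptyl-2-hydroxy-4-[(3-oxobutanoyl)oxy]benzoate; 7 malonyl dichloride
Product: 9 benzyl 6-heptyl-2-hydroxy-4-{[4-hydroxy-6-methyl-2-oxo-2H-pyran-5-carbonyl]oxy}benzoate, via acyl chloride 8 (not isolated)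
Conditions: 7 (1.2 equiv), ClCH2CH2Cl, 0 → 60 °C, N2 sweep
Reagents that add atoms: none
Why: Cyclocondensation of a beta-keto ester with malonyl dichloride, in which C-acylation at the doubly activated carbon is followed by 6-exo lactonisation of the ketone enol oxygen onto the second acid chloride to give the 4-hydroxy-2-pyrone; without base the chelated phenol and the benzyl ester should remain spectators.

Step 5
Reactants: 9 benzyl 6-heptyl-2-hydroxy-4-{[4-hydroxy-6-methyl-2-oxo-2H-pyran-5-carbonyl]oxy}benzoate
Product: 10 benzyl 2-(benzyloxy)-4-{[4-(benzyloxy)-6-methyl-2-oxo-2H-pyran-5-carbonyl]oxy}-6-heptylbenzoate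
Conditions: BnOH (3 equiv), PPh3 (3 equiv), DIAD (3 equiv), THF, 0 → 45 °C
Reagents that add atoms: benzyl alcohol, OCc1ccccc1
Why: Mitsunobu etherification, in which the acidic pyrone hydroxyl is alkylated on O4 (the usual outcome for 4-hydroxy-2-pyrones) and the chelated salicylate hydroxyl follows with excess reagent and gentle warming, under neutral conditions that spare the aryl ester.

Step 6
Reactants: 11 trimethylsilyl acetate
Product: 13 1,1-bis(trimethylsilyloxy)ethene, via lithium 1-(trimethylsilyloxy)ethenolate 12 (not isolated)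
Conditions: LiN(iPr)2 (1.05 equiv), THF, −78 °C; Me3SiCl (1.1 equiv), −78 °C → rt; filtration, distillation under reduced pressure
Reagents that add atoms: chlorotrimethylsilane, C[Si](C)(C)Cl
Why: Kinetic deprotonation of the silyl ester and O-silylation of the resulting enolate (silyl ketene acetal formation), oxygen being the preferred site for the hard silicon electrophile.

Step 7
Reactants: 10 benzyl 2-(benzyloxy)-4-{[4-(benzyloxy)-6-methyl-2-oxo-2H-pyran-5-carbonyl]oxy}-6-heptylbenzoate; 13 1,1-bis(trimethylsilyloxy)ethene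
Product: 17 benzyl 2-(benzyloxy)-4-{[2-(benzyloxy)-4-hydroxy-6-methylbenzoyl]oxy}-6-heptylbenzoate, via bridged lactone 14 (not isolated), via cyclohexadiene 15 (not isolated), via aryl silyl ether 16 (not isolated)
Conditions: 13 (4 equiv), toluene, 120 °C, sealed tube; then 1 M HCl, THF, 0 °C
Reagents that add atoms: none
Why: Proposed new method: the CH2 terminus of 13 should attack pyrone C6, the carbon beta to the 5-ester carbonyl, while the bis(silyloxy) carbon closes onto C3, the beta carbon of the 4-benzyloxy enol ether, in an asynchronous inverse-electron-demand Diels–Alder addition that gives the 2-oxabicyclo[2.2.2]octenone 14; cycloreversion then expels CO2 to give diene 15, 1,2-elimination of trimethylsilanol aromatises it to 16, and dilute acid frees the phenol. The nearest established reaction type is the conversion of coumalate esters into para-alkoxybenzoates by cycloaddition with ketene acetals, CO2 extrusion and alcohol elimination; a pyrone carrying both a 4-alkoxy and a 6-methyl group has not been taken through it. Ring A is closed by an intermolecular two-component [4+2] annulation (pyrone C3 to C6 as the four-carbon unit, the ketene acetal as the two-carbon unit) and then made aromatic by the two eliminations. No stereocentre is created in 17, since the two bridgehead centres of racemic 14 disappear with the CO2. The selectivity required is regiochemical (CH2 to C6, oxygenated carbon to C3) and it is secured by the matched polarisation of the 5-acyl pyrone, with the 4-benzyloxy group also shielding C4 from conjugate attack and fixing the ring as the 2-pyrone tautomer. The benzyl ester, benzyl ethers and aryl ester carry no acidic hydrogen and should tolerate the neutral thermal conditions, so the sensitive ketene acetal is spent only on the pyrone.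

Step 8
Reactants: 17 benzyl 2-(benzyloxy)-4-{[2-(benzyloxy)-4-hydroxy-6-methylbenzoyl]oxy}-6-heptylbenzoate
Product: 18 4-[(2,4-dihydroxy-6-methylbenzoyl)oxy]-6-heptyl-2-hydroxybenzoic acid
Conditions: H2 (1 atm), 10% Pd/C, EtOAc, rt
Reagents that add atoms: none
Why: Catalytic hydrogenolysis cleaves the benzylic C–O bonds of the benzyl ester and both benzyl ethers, while the depside aryl ester, the arenes and the heptyl chain are inert under these neutral conditions.

Compound list
1 | 5-heptylresorcinol | CCCCCCCc1cc(O)cc(O)c1 | starting material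
2 | 6-heptyl-2,4-dihydroxybenzoic acid | CCCCCCCc1cc(O)cc(O)c1C(=O)O | intermediate
3 | benzyl 6-heptyl-2,4-dihydroxybenzoate | CCCCCCCc1cc(O)cc(O)c1C(=O)OCc1ccccc1 | intermediate
4 | 2,2,6-trimethyl-4H-1,3-dioxin-4-one | CC1=CC(=O)OC(C)(C)O1 | starting material
5 | acetylketene (3-oxobut-1-en-1-one), not isolated | CC(=O)C=C=O | intermediate
6 | benzyl 6-heptyl-2-hydroxy-4-[(3-oxobutanoyl)oxy]benzoate | CCCCCCCc1cc(OC(=O)CC(C)=O)cc(O)c1C(=O)OCc1ccccc1 | intermediate
7 | malonyl dichloride | O=C(Cl)CC(=O)Cl | starting material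
8 | benzyl 4-[(2-acetyl-5-chloro-3,5-dioxopentanoyl)oxy]-6-heptyl-2-hydroxybenzoate, not isolated | CCCCCCCc1cc(OC(=O)C(C(C)=O)C(=O)CC(=O)Cl)cc(O)c1C(=O)OCc1ccccc1 | intermediate
9 | benzyl 6-heptyl-2-hydroxy-4-{[4-hydroxy-6-methyl-2-oxo-2H-pyran-5-carbonyl]oxy}benzoate | CCCCCCCc1cc(OC(=O)C2=C(C)OC(=O)C=C2O)cc(O)c1C(=O)OCc1ccccc1 | intermediate
10 | benzyl 2-(benzyloxy)-4-{[4-(benzyloxy)-6-methyl-2-oxo-2H-pyran-5-carbonyl]oxy}-6-heptylbenzoate | CCCCCCCc1cc(OC(=O)C2=C(C)OC(=O)C=C2OCc2ccccc2)cc(OCc2ccccc2)c1C(=O)OCc1ccccc1 | intermediate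
11 | trimethylsilyl acetate | CC(=O)O[Si](C)(C)C | starting material
12 | lithium 1-(trimethylsilyloxy)ethen-1-olate, not isolated | [Li+].[O-]C(=C)O[Si](C)(C)C | intermediate
13 | 1,1-bis(trimethylsilyloxy)ethene | C=C(O[Si](C)(C)C)O[Si](C)(C)C | intermediate
14 | benzyl 2-(benzyloxy)-4-({5-(benzyloxy)-1-methyl-3-oxo-8,8-bis[(trimethylsilyl)oxy]-2-oxabicyclo[2.2.2]oct-5-ene-6-carbonyl}oxy)-6-heptylbenzoate, racemic with one enantiomer written, not isolated | CCCCCCCc1cc(OC(=O)C2=C(OCc3ccccc3)[C@H]3C(=O)O[C@]2(C)CC3(O[Si](C)(C)C)O[Si](C)(C)C)cc(OCc2ccccc2)c1C(=O)OCc1ccccc1 | intermediate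
15 | benzyl 2-(benzyloxy)-4-({6-(benzyloxy)-2-methyl-4,4-bis[(trimethylsilyl)oxy]cyclohexa-1,5-diene-1-carbonyl}oxy)-6-heptylbenzoate, not isolated | CCCCCCCc1cc(OC(=O)C2=C(C)CC(O[Si](C)(C)C)(O[Si](C)(C)C)C=C2OCc2ccccc2)cc(OCc2ccccc2)c1C(=O)OCc1ccccc1 | intermediate
16 | benzyl 2-(benzyloxy)-4-({2-(benzyloxy)-6-methyl-4-[(trimethylsilyl)oxy]benzoyl}oxy)-6-heptylbenzoate, not isolated | CCCCCCCc1cc(OC(=O)c2c(C)cc(O[Si](C)(C)C)cc2OCc2ccccc2)cc(OCc2ccccc2)c1C(=O)OCc1ccccc1 | intermediate
17 | benzyl 2-(benzyloxy)-4-{[2-(benzyloxy)-4-hydroxy-6-methylbenzoyl]oxy}-6-heptylbenzoate | CCCCCCCc1cc(OC(=O)c2c(C)cc(O)cc2OCc2ccccc2)cc(OCc2ccccc2)c1C(=O)OCc1ccccc1 | intermediate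
18 | 4-[(2,4-dihydroxy-6-methylbenzoyl)oxy]-6-heptyl-2-hydroxybenzoic acid | CCCCCCCc1cc(OC(=O)c2c(C)cc(O)cc2O)cc(O)c1C(=O)O | target

Total step count: 8 (seven in the main line and one for the ketene acetal).
Longest linear sequence: 7 steps (steps 1, 2, 3, 4, 5, 7 and 8, from 5-heptylresorcinol).

Steps most likely to fail

Step 7. The cycloaddition may be too slow: the 4-benzyloxy group raises the acceptor orbital of the diene and the 6-methyl group crowds the carbon attacked first. Thermal oxygen-to-carbon silyl migration in the ketene acetal, or conjugate addition that stops before ring closure, could then take over. The fallback uses the established depside esterification; it sets out from 3 and returns to the route at 18. Commercial methyl 2,4-dihydroxy-6-methylbenzoate (COC(=O)c1c(C)cc(O)cc1O) would be benzylated (BnBr, K2CO3, DMF, 60 °C) to methyl 2,4-bis(benzyloxy)-6-methylbenzoate F1 and saponified (KOH, aqueous DMSO, 80 °C) to 2,4-bis(benzyloxy)-6-methylbenzoic acid F2. Activation of F2 as its mixed trifluoroacetic anhydride ((CF3CO)2O, toluene, rt) should acylate the unchelated 4-hydroxyl of 3 and give benzyl 4-{[2,4-bis(benzyloxy)-6-methylbenzoyl]oxy}-6-heptyl-2-hydroxybenzoate F3. Hydrogenolysis under the conditions of step 8 then gives 18.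

Step 4. The one-pot double acylation may be outrun by acylation of the chelated phenol or by self-condensation of malonyl dichloride before the pyrone ring closes. The fallback makes the two bonds separately; it sets out from 6 and returns at 9. Commercial 3-(tert-butoxy)-3-oxopropanoic acid (CC(C)(C)OC(=O)CC(=O)O) would be converted with 1-chloro-N,N,2-trimethylprop-1-en-1-amine (CH2Cl2, 0 °C) into tert-butyl 3-chloro-3-oxopropanoate F4. F4 would be used at once to C-acylate 6 (MgCl2, pyridine, CH2Cl2, 0 °C) and give benzyl 4-{[2-acetyl-5-(tert-butoxy)-3,5-dioxopentanoyl]oxy}-6-heptyl-2-hydroxybenzoate F5. CF3CO2H (CH2Cl2, 0 °C) cleaves the tert-butyl ester to benzyl 4-[(2-acetyl-4-carboxy-3-oxobutanoyl)oxy]-6-heptyl-2-hydroxybenzoate F6. F6 is not isolated; (CF3CO)2O added to the same flask at 0 °C closes it by enol lactonisation to 9.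

Step 5. Etherification of the hydrogen-bonded salicylate hydroxyl may stall, or prolonged forcing may erode the O4 selectivity at the pyrone. The fallback splits the two etherifications; it sets out from 9 and returns at 10. A Mitsunobu reaction with only 1.1 equivalents of BnOH, PPh3 and DIAD (THF, 0 °C → rt) should touch only the acidic pyrone hydroxyl and give benzyl 4-{[4-(benzyloxy)-6-methyl-2-oxo-2H-pyran-5-carbonyl]oxy}-6-heptyl-2-hydroxybenzoate F7. The remaining phenol would then be benzylated by Williamson etherification (BnBr, K2CO3, acetone, 50 °C) to reach 10; the hindered depside-type aryl ester is expected to survive these conditions.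

Further compounds
F1 | step 7 | methyl 2,4-bis(benzyloxy)-6-methylbenzoate | COC(=O)c1c(C)cc(OCc2ccccc2)cc1OCc1ccccc1
F2 | step 7 | 2,4-bis(benzyloxy)-6-methylbenzoic acid | OC(=O)c1c(C)cc(OCc2ccccc2)cc1OCc1ccccc1
F3 | step 7 | benzyl 4-{[2,4-bis(benzyloxy)-6-methylbenzoyl]oxy}-6-heptyl-2-hydroxybenzoate | CCCCCCCc1cc(OC(=O)c2c(C)cc(OCc3ccccc3)cc2OCc2ccccc2)cc(O)c1C(=O)OCc1ccccc1
F4 | step 4 | tert-butyl 3-chloro-3-oxopropanoate | CC(C)(C)OC(=O)CC(=O)Cl
F5 | step 4 | benzyl 4-{[2-acetyl-5-(tert-butoxy)-3,5-dioxopentanoyl]oxy}-6-heptyl-2-hydroxybenzoate | CCCCCCCc1cc(OC(=O)C(C(C)=O)C(=O)CC(=O)OC(C)(C)C)cc(O)c1C(=O)OCc1ccccc1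
F6 | step 4 | benzyl 4-[(2-acetyl-4-carboxy-3-oxobutanoyl)oxy]-6-heptyl-2-hydroxybenzoate | CCCCCCCc1cc(OC(=O)C(C(C)=O)C(=O)CC(=O)O)cc(O)c1C(=O)OCc1ccccc1
F7 | step 5 | benzyl 4-{[4-(benzyloxy)-6-methyl-2-oxo-2H-pyran-5-carbonyl]oxy}-6-heptyl-2-hydroxybenzoate | CCCCCCCc1cc(OC(=O)C2=C(C)OC(=O)C=C2OCc2ccccc2)cc(O)c1C(=O)OCc1ccccc1
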